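**Retrosynthetic overview**
1. The two prenyl groups go on last. Both are delivered from O7 by two rounds of 1,1-dimethylpropargyl ether formation, Lindlar reduction and aromatic Claisen shift (first to C8, then to C6), followed by MOM removal. The hydrogen-bonded 5-OH is never alkylated.
2. Ring C (the pyranone) is cut at O1–C8a and C4–C4a. An aryne takes up the enol oxygen and the ester carbon of a β-formyl arylacetate in one operation.
3. The feature behind this cut: ring A carries O1 on C8a, the C4 carbonyl on C4a and an oxygen on C5, on three neighbouring carbons. A 3-alkoxybenzyne gives exactly this pattern, with the nucleophile at the carbon meta to the alkoxy group and the electrophile at the carbon ortho to it. The C7 oxygen is the second benzyloxy group of the aryne.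
4. The aryne precursor comes from 3,5-bis(benzyloxy)phenol (bromination, then silylation, retro-Brook shift and triflation). The enol ester comes from 4-hydroxy-2-methoxybenzaldehyde (MOM ether, then acid-catalysed diazoacetate homologation with 1,2-aryl shift).
5. Ring order: rings A and B are bought; ring C is the only ring formed (step 5).

Key step: step 5

Remarks on the chemistry:
- The target has no stereocentre and no stereogenic double bond, so no stereocontrol is needed.
- The enol ester is carried as the ethyl ester; the alkoxy group is lost in the key step.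
- The first Claisen shift (step 8) is written for the expected C8 isomer. Any C6 isomer would give the same compound 21 after steps 9 and 10, so the regiochemistry of that step is not critical.

Step 1
Reactants: 1 3,5-bis(benzyloxy)phenol
Product: 2 3,5-bis(benzyloxy)-2-bromophenol
Conditions: NBS (1.0 equiv), CH2Cl2, −78 °C
Reagents that add atoms: N-bromosuccinimide, O=C1CCC(=O)N1Br
Why: Electrophilic aromatic bromination of a phloroglucinol-type ring, where one equivalent of NBS at low temperature should monobrominate ortho to the free hydroxyl (two equivalent sites, hydrogen-bond-assisted delivery); any 4-bromo isomer would be removed by chromatography.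

Step 2
Reactants: 2 3,5-bis(benzyloxy)-2-bromophenol
Product: 6 3,5-bis(benzyloxy)-2-(trimethylsilyl)phenyl trifluoromethanesulfonate, via aryl trimethylsilyl ether 3 (not isolated), via aryllithium 4 (not isolated), via lithium 2-silylphenoxide 5 (not isolated)
Conditions: HMDS, THF, 65 °C, evaporate; n-BuLi, THF, −78 °C; then Tf2O, −78 °C
Reagents that add atoms: hexamethyldisilazane, C[Si](C)(C)N[Si](C)(C)C; trifluoromethanesulfonic anhydride, O=S(=O)(OS(=O)(=O)C(F)(F)F)C(F)(F)F
Why: Standard ortho-silyl aryl triflate synthesis: O-silylation, bromine–lithium exchange (faster than benzylic deprotonation at −78 °C), 1,3-retro-Brook O-to-C silyl shift driven by phenoxide formation, and O-triflation.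

Step 3
Reactants: 7 4-hydroxy-2-methoxybenzaldehyde
Product: 8 2-methoxy-4-(methoxymethoxy)benzaldehyde
Conditions: MOMCl, i-Pr2NEt, CH2Cl2, 0 °C to rt
Reagents that add atoms: chloromethyl methyl ether, COCCl
Why: Williamson-type O-alkylation of the phenol gives a MOM acetal that tolerates fluoride, base, hydrogenation and heat in the later steps.

Step 4
Reactants: 8 2-methoxy-4-(methoxymethoxy)benzaldehyde; 9 ethyl diazoacetate
Product: 10 ethyl (Z)-3-hydroxy-2-[2-methoxy-4-(methoxymethoxy)phenyl]prop-2-enoate
Conditions: HBF4·OEt2 (10 mol%), CH2Cl2, −78 °C, slow addition of 9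
Reagents that add atoms: none
Why: Acid-catalysed addition of the diazo ester to the aldehyde followed by loss of N2 with 1,2-shift of the electron-rich 2,4-dialkoxyphenyl group (semipinacol-type homologation; aryl migration should outrun the hydride shift of the Roskamp reaction) gives the formyl ester as its hydrogen-bonded Z-enol, and catalytic acid at −78 °C without water should leave the MOM acetal intact.

Step 5
Reactants: 6 3,5-bis(benzyloxy)-2-(trimethylsilyl)phenyl trifluoromethanesulfonate; 10 ethyl (Z)-3-hydroxy-2-[2-methoxy-4-(methoxymethoxy)phenyl]prop-2-enoate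
Product: 13 5,7-bis(benzyloxy)-3-[2-methoxy-4-(methoxymethoxy)phenyl]-4H-chromen-4-one, via aryne 11 (not isolated), via aryl caesium enol ether 12 (not isolated)
Conditions: CsF (4 equiv), 6 (1.3 equiv), THF, 65 °C
Reagents that add atoms: none
Why: Proposed new method: fluoride removes the silyl group of 6 and triflate leaves to give aryne 11, the caesium enolate of 10 adds through its terminal oxygen to the aryne carbon meta to the 3-benzyloxy group (O1–C8a), and the aryl anion 12 formed at the future C4a attacks the cis ester carbonyl and expels ethoxide (C4a–C4). The closest known reaction is the fluoride-induced annulation of arynes with salicylate esters to xanthones, where a phenoxide adds and the ester captures the aryl anion; here the phenoxide is replaced by the enolate oxygen of a β-formyl ester. The pyranone closes by 6-exo-trig attack of the aryl carbanion on the ester C=O with loss of ethoxide, and no stereocentre is formed. The regiochemistry on the aryne rests on the inductive control of 3-alkoxyarynes, which puts the nucleophile remote from the alkoxy group and the carbanion next to it. O-arylation should beat C-arylation because the α-carbon bears no hydrogen and is shielded by the twisted ortho-methoxyaryl group and the ester, and caesium chelation between the two oxygens in THF should hold the enolate in the Z form needed for acyl capture. THF is chosen over acetonitrile so that protonation of 12 does not outrun ring closure.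

Step 6
Reactants: 13 5,7-bis(benzyloxy)-3-[2-methoxy-4-(methoxymethoxy)phenyl]-4H-chromen-4-one
Product: 14 5,7-dihydroxy-3-[2-methoxy-4-(methoxymethoxy)phenyl]-4H-chromen-4-one
Conditions: H2 (1 atm), 10% Pd/C, EtOAc–MeOH, rt
Reagents that add atoms: none
Why: Hydrogenolysis of the two benzyl aryl ethers, which should spare the MOM acetal and, if stopped when 13 is consumed, the slowly reduced C2=C3 bond of the isoflavone.

Step 7
Reactants: 14 5,7-dihydroxy-3-[2-methoxy-4-(methoxymethoxy)phenyl]-4H-chromen-4-one; 15 3-chloro-3-methylbut-1-yne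
Product: 16 5-hydroxy-3-[2-methoxy-4-(methoxymethoxy)phenyl]-7-[(2-methylbut-3-yn-2-yl)oxy]-4H-chromen-4-one
Conditions: K2CO3, KI, CuI (cat.), acetone, 60 °C
Reagents that add atoms: none
Why: Copper-assisted Williamson-type O-alkylation with a tertiary propargylic chloride, selective for the acidic, unchelated 7-OH because the 5-OH is held in a hydrogen bond to the C4 carbonyl.

Step 8
Reactants: 16 5-hydroxy-3-[2-methoxy-4-(methoxymethoxy)phenyl]-7-[(2-methylbut-3-yn-2-yl)oxy]-4H-chromen-4-one
Product: 18 5,7-dihydroxy-3-[2-methoxy-4-(methoxymethoxy)phenyl]-8-(3-methylbut-2-en-1-yl)-4H-chromen-4-one, via dimethylallyl ether 17 (not isolated)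
Conditions: H2 (1 atm), Lindlar cat., quinoline, EtOAc, rt; filter, evaporate; xylenes, 130 °C
Reagents that add atoms: none
Why: Lindlar semihydrogenation of the terminal alkyne followed by an aromatic Claisen [3,3] shift of the 1,1-dimethylallyl ether, which delivers a prenyl group to an ortho carbon of O7, expected mainly C8.

Step 9
Reactants: 18 5,7-dihydroxy-3-[2-methoxy-4-(methoxymethoxy)phenyl]-8-(3-methylbut-2-en-1-yl)-4H-chromen-4-one; 15 3-chloro-3-methylbut-1-yne
Product: 19 5-hydroxy-3-[2-methoxy-4-(methoxymethoxy)phenyl]-8-(3-methylbut-2-en-1-yl)-7-[(2-methylbut-3-yn-2-yl)oxy]-4H-chromen-4-one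
Conditions: DBU (1.2 equiv), CuCl2·2H2O (cat.), MeCN, 0 °C to rt
Reagents that add atoms: none
Why: Copper-catalysed propargylic etherification, which is suited to ortho-substituted phenols and should again take only the 7-OH because the 5-OH stays chelated to the carbonyl.

Step 10
Reactants: 19 5-hydroxy-3-[2-methoxy-4-(methoxymethoxy)phenyl]-8-(3-methylbut-2-en-1-yl)-7-[(2-methylbut-3-yn-2-yl)oxy]-4H-chromen-4-one
Product: 21 5,7-dihydroxy-3-[2-methoxy-4-(methoxymethoxy)phenyl]-6,8-bis(3-methylbut-2-en-1-yl)-4H-chromen-4-one, via dimethylallyl ether 20 (not isolated)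
Conditions: H2 (1 atm), Lindlar cat., quinoline, EtOAc, rt; filter, evaporate; xylenes, 130 °C
Reagents that add atoms: none
Why: Lindlar semihydrogenation (the trisubstituted prenyl alkene is not touched) and a second aromatic Claisen [3,3] shift, which can end only at C6, the one free ortho position of O7.

Step 11
Reactants: 21 5,7-dihydroxy-3-[2-methoxy-4-(methoxymethoxy)phenyl]-6,8-bis(3-methylbut-2-en-1-yl)-4H-chromen-4-one
Product: 22 5,7-dihydroxy-3-(4-hydroxy-2-methoxyphenyl)-6,8-bis(3-methylbut-2-en-1-yl)-4H-chromen-4-one (CNP0189279.0)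
Conditions: 3 M aq. HCl, MeOH, rt to 40 °C
Reagents that add atoms: none
Why: Acid-catalysed acetal exchange removes the aryl MOM ether, and dilute acid at or below 40 °C should do so faster than it protonates the trisubstituted prenyl alkenes.

**Compound list**
1 | 3,5-bis(benzyloxy)phenol | Oc1cc(OCc2ccccc2)cc(OCc2ccccc2)c1 | starting material
2 | 3,5-bis(benzyloxy)-2-bromophenol | Oc1cc(OCc2ccccc2)cc(OCc2ccccc2)c1Br | intermediate
3 | [3,5-bis(benzyloxy)-2-bromophenoxy]trimethylsilane | C[Si](C)(C)Oc1cc(OCc2ccccc2)cc(OCc2ccccc2)c1Br | intermediate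
4 | [2,4-bis(benzyloxy)-6-(trimethylsilyloxy)phenyl]lithium | [Li]c1c(O[Si](C)(C)C)cc(OCc2ccccc2)cc1OCc1ccccc1 | intermediate
5 | lithium 3,5-bis(benzyloxy)-2-(trimethylsilyl)phenoxide | [Li+].[O-]c1cc(OCc2ccccc2)cc(OCc2ccccc2)c1[Si](C)(C)C | intermediate
6 | 3,5-bis(benzyloxy)-2-(trimethylsilyl)phenyl trifluoromethanesulfonate | C[Si](C)(C)c1c(OS(=O)(=O)C(F)(F)F)cc(OCc2ccccc2)cc1OCc1ccccc1 | intermediate
7 | 4-hydroxy-2-methoxybenzaldehyde | COc1cc(O)ccc1C=O | starting material
8 | 2-methoxy-4-(methoxymethoxy)benzaldehyde | COCOc1ccc(C=O)c(OC)c1 | intermediate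
9 | ethyl diazoacetate | CCOC(=O)C=[N+]=[N-] | starting material
10 | ethyl (Z)-3-hydroxy-2-[2-methoxy-4-(methoxymethoxy)phenyl]prop-2-enoate | CCOC(=O)/C(=C\O)c1ccc(OCOC)cc1OC | intermediate
11 | 3,5-bis(benzyloxy)benzyne (1,2-didehydro-3,5-bis(benzyloxy)benzene) | C1#CC(OCc2ccccc2)=CC(OCc2ccccc2)=C1 | intermediate
12 | caesium 2,4-bis(benzyloxy)-6-{[(Z)-3-ethoxy-2-[2-methoxy-4-(methoxymethoxy)phenyl]-3-oxoprop-1-en-1-yl]oxy}phenide | CCOC(=O)/C(=C\Oc1cc(OCc2ccccc2)cc(OCc2ccccc2)c1[Cs])c1ccc(OCOC)cc1OC | intermediate
13 | 5,7-bis(benzyloxy)-3-[2-methoxy-4-(methoxymethoxy)phenyl]-4H-chromen-4-one | COCOc1ccc(-c2coc3cc(OCc4ccccc4)cc(OCc4ccccc4)c3c2=O)c(OC)c1 | intermediate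
14 | 5,7-dihydroxy-3-[2-methoxy-4-(methoxymethoxy)phenyl]-4H-chromen-4-one | COCOc1ccc(-c2coc3cc(O)cc(O)c3c2=O)c(OC)c1 | intermediate
15 | 3-chloro-3-methylbut-1-yne | CC(C)(Cl)C#C | starting material
16 | 5-hydroxy-3-[2-methoxy-4-(methoxymethoxy)phenyl]-7-[(2-methylbut-3-yn-2-yl)oxy]-4H-chromen-4-one | COCOc1ccc(-c2coc3cc(OC(C)(C)C#C)cc(O)c3c2=O)c(OC)c1 | intermediate
17 | 5-hydroxy-3-[2-methoxy-4-(methoxymethoxy)phenyl]-7-[(2-methylbut-3-en-2-yl)oxy]-4H-chromen-4-one | COCOc1ccc(-c2coc3cc(OC(C)(C)C=C)cc(O)c3c2=O)c(OC)c1 | intermediate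
18 | 5,7-dihydroxy-3-[2-methoxy-4-(methoxymethoxy)phenyl]-8-(3-methylbut-2-en-1-yl)-4H-chromen-4-one | COCOc1ccc(-c2coc3c(CC=C(C)C)c(O)cc(O)c3c2=O)c(OC)c1 | intermediate
19 | 5-hydroxy-3-[2-methoxy-4-(methoxymethoxy)phenyl]-8-(3-methylbut-2-en-1-yl)-7-[(2-methylbut-3-yn-2-yl)oxy]-4H-chromen-4-one | COCOc1ccc(-c2coc3c(CC=C(C)C)c(OC(C)(C)C#C)cc(O)c3c2=O)c(OC)c1 | intermediate
20 | 5-hydroxy-3-[2-methoxy-4-(methoxymethoxy)phenyl]-8-(3-methylbut-2-en-1-yl)-7-[(2-methylbut-3-en-2-yl)oxy]-4H-chromen-4-one | COCOc1ccc(-c2coc3c(CC=C(C)C)c(OC(C)(C)C=C)cc(O)c3c2=O)c(OC)c1 | intermediate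
21 | 5,7-dihydroxy-3-[2-methoxy-4-(methoxymethoxy)phenyl]-6,8-bis(3-methylbut-2-en-1-yl)-4H-chromen-4-one | COCOc1ccc(-c2coc3c(CC=C(C)C)c(O)c(CC=C(C)C)c(O)c3c2=O)c(OC)c1 | intermediate
22 | 5,7-dihydroxy-3-(4-hydroxy-2-methoxyphenyl)-6,8-bis(3-methylbut-2-en-1-yl)-4H-chromen-4-one | COc1cc(O)ccc1-c1coc2c(CC=C(C)C)c(O)c(CC=C(C)C)c(O)c2c1=O | target

**Step count**
Total: 11 steps. Longest linear sequence: 9 steps (1 → 2 → 6 → 13 → 14 → 16 → 18 → 19 → 21 → 22). The branch 7 → 8 → 10 joins at step 5 and is equally long.

**Steps most likely to fail**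

Step 5 (proposed new method). Three processes could take the material away: C-arylation of the ambident enolate followed by insertion into the C–C bond, protonation of the aryl anion before it reaches the ester, and O-arylation in the geometry that keeps the ester out of reach.

Step 4. The MOM acetal may be lost under the acid, or hydride may shift in place of the aryl group, which would give the β-keto ester. The fallback is the classical formylation of an arylacetate; it sets out from 8 and comes back at 10. Reductive cyanation of 8 (TosMIC, t-BuOK, DME, −40 °C, then MeOH, reflux; Van Leusen) would give [2-methoxy-4-(methoxymethoxy)phenyl]acetonitrile F1. Basic hydrolysis (KOH, EtOH–H2O, reflux) would give [2-methoxy-4-(methoxymethoxy)phenyl]acetic acid F2. Alkylation (EtI, K2CO3, DMF) would give ethyl [2-methoxy-4-(methoxymethoxy)phenyl]acetate F3. Crossed Claisen condensation with ethyl formate (NaH, THF) would then give 10. No acid is used anywhere in this sequence.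

Step 11. Acid may add an ortho-prenyl group to a neighbouring phenol (chroman formation) or hydrate a prenyl alkene while the MOM ether is being cleaved. The fallback moves the acetal cleavage ahead of the second Claisen shift; it sets out from 19 and comes back at 22. In 19 the only prenyl group sits at C8 between the O7 ether and ring oxygen O1, with no free phenol next to it. Treatment of isomerically pure 19 with HCl in MeOH at rt would give 5-hydroxy-3-(4-hydroxy-2-methoxyphenyl)-8-(3-methylbut-2-en-1-yl)-7-[(2-methylbut-3-yn-2-yl)oxy]-4H-chromen-4-one F4. Lindlar semihydrogenation would give 5-hydroxy-3-(4-hydroxy-2-methoxyphenyl)-8-(3-methylbut-2-en-1-yl)-7-[(2-methylbut-3-en-2-yl)oxy]-4H-chromen-4-one F5. Heating in xylenes would bring the Claisen shift to C6 and give 22 directly, so the last step would be neutral and thermal.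

**Further compounds**
F1 | step 4 | [2-methoxy-4-(methoxymethoxy)phenyl]acetonitrile | N#CCc1ccc(OCOC)cc1OC
F2 | step 4 | [2-methoxy-4-(methoxymethoxy)phenyl]acetic acid | OC(=O)Cc1ccc(OCOC)cc1OC
F3 | step 4 | ethyl [2-methoxy-4-(methoxymethoxy)phenyl]acetate | CCOC(=O)Cc1ccc(OCOC)cc1OC
F4 | step 11 | 5-hydroxy-3-(4-hydroxy-2-methoxyphenyl)-8-(3-methylbut-2-en-1-yl)-7-[(2-methylbut-3-yn-2-yl)oxy]-4H-chromen-4-one | COc1cc(O)ccc1-c1coc2c(CC=C(C)C)c(OC(C)(C)C#C)cc(O)c2c1=O
F5 | step 11 | 5-hydroxy-3-(4-hydroxy-2-methoxyphenyl)-8-(3-methylbut-2-en-1-yl)-7-[(2-methylbut-3-en-2-yl)oxy]-4H-chromen-4-one | COc1cc(O)ccc1-c1coc2c(CC=C(C)C)c(OC(C)(C)C=C)cc(O)c2c1=O
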